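**Plan**
- Retrosynthesis: both C8 methyls come from CHO. Ring B′ is cut at C7′–C8′ and C9′–C10′, and ring B at C7–C8 and C9–C10, as two [4+2] cycloadditions of one achiral ring-A diene. The linking enal C8=C9 is cut by cross-metathesis.
- Enabling feature: in ring B′ the unit C8′–C9′ sits between C7′ and C10′, and C10′=C5′ can lie in ring A′. A ring A′ cyclohexene with a 2-silyloxyvinyl group on C5′ is therefore the 1-oxy diene C7′=C6′–C5′=C10′. The C7′ oxygen steers regiochemistry and is later expelled to bring H-5′ in cis to the C10′ methyl.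
- Forward order: ring-A diene, then ring B′ (step 6), CHO to CH3, chain extension to a new enal, ring B by a second cycloaddition, double reductive 1,3-transposition, conjugation of the left aldehyde, reductions.
- Stereochemistry: the absolute sense comes from a chiral oxazaborolidinium catalyst in both cycloadditions. C8′, C9′, C10′ (and C9, C10) follow from E-dienophile geometry and endo addition. C5 and C5′ follow from anti palladium–formate hydrogenolysis directed by the 7α-oxygen. C3 and C3′ follow from convex-face hydride reduction.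

Key step: step 6

**Remarks**
- Locants: each bicyclic half is numbered C1–C10 (ring A = C1–C5, C10; ring B = C5–C10). C4 carries the gem-dimethyl group, C10 the angular methyl, C9 the linking chain C11–C12, and C26 is the carbon on C8. Primed locants are the saturated half. β is the face carrying the C10 methyl.
- Structure as read from the SMILES: both decalins are cis-fused (H-5 β, cis to the C10 methyl), with 3α-OH and 9α-H; the C8′ methyl is α.
- Assumption: the (S)-oxazaborolidinium salt is taken to give the diene face shown; if the opposite sense is found, its enantiomer is used with no other change.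

**Step 1**
Reactants: 1 2,2-dimethylcyclohexane-1,3-dione; 2 ethane-1,2-diol
Product: 3 6,6-dimethyl-1,4-dioxaspiro[4.5]decan-7-one
Conditions: ethane-1,2-diol (1.1 equiv), p-TsOH·H2O (cat.), benzene, reflux, Dean–Stark
Reagents that add atoms: ethane-1,2-diol, OCCO
Why: Acid-catalysed ketalisation should stop at the monoketal because the remaining carbonyl is then flanked by the quaternary carbon and the dioxolane; no stereocentre is formed.

**Step 2**
Reactants: 3 monoketal; 4 iodomethane
Product: 5 6,6,8-trimethyl-1,4-dioxaspiro[4.5]decan-7-one (racemic)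
Conditions: LiN(i-Pr)2, THF, −78 °C; MeI, −78 → 0 °C
Reagents that add atoms: iodomethane, CI
Why: Enolate alkylation can occur only at C8 because the other α-carbon is quaternary; the new stereocentre is racemic and is erased in step 4.

**Step 3**
Reactants: 5 methyl ketone; 6 (Z)-1-bromo-2-ethoxyethene
Product: 8 2-(6,6,8-trimethyl-1,4-dioxaspiro[4.5]decan-7-ylidene)acetaldehyde, via carbinol 7 (not isolated)
Conditions: 6, t-BuLi (2 equiv), THF, −78 °C; add 5 (premixed with anhydrous CeCl3), −78 → 0 °C; then 0.5 M HCl, THF, 0 °C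
Reagents that add atoms: (Z)-1-bromo-2-ethoxyethene, CCO/C=C\Br; water, O
Why: 1,2-Addition of (Z)-2-ethoxyvinyllithium followed by acid hydrolysis of the enol ether with loss of water (formyl-olefination by a Meyer–Schuster-type allylic transposition) should give the enal, whose exocyclic alkene geometry is irrelevant because step 4 erases it.

**Step 4**
Reactants: 8 enal; 9 tert-butyldimethylsilyl trifluoromethanesulfonate
Product: 10 tert-butyl(dimethyl){[(E)-2-(6,6,8-trimethyl-1,4-dioxaspiro[4.5]dec-7-en-7-yl)ethenyl]oxy}silane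
Conditions: TBSOTf, Et3N, CH2Cl2, 0 °C → rt
Reagents that add atoms: tert-butyldimethylsilyl trifluoromethanesulfonate, CC(C)(C)[Si](C)(C)OS(=O)(=O)C(F)(F)F
Why: Vinylogous silyl enol ether formation (O-silylation, then γ-deprotonation) can remove only H-8 since C6 is quaternary, and the s-trans enal should give the (E)-silyloxyvinyl group.

**Step 5**
Reactants: 11 pent-4-enal; 12 2-(triphenyl-λ5-phosphanylidene)acetaldehyde
Product: 13 (2E)-hepta-2,6-dienal
Conditions: toluene, 80 °C, aldehyde in slight excess
Reagents that add atoms: 2-(triphenyl-λ5-phosphanylidene)acetaldehyde, O=CC=P(c1ccccc1)(c1ccccc1)c1ccccc1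
Why: Wittig olefination with the stabilised formylmethylene ylide should give the (E)-enal, the excess aldehyde limiting a second homologation.

**Step 6**
Reactants: 10 silyloxy diene; 13 (2E)-hepta-2,6-dienal
Product: 14 ring-B′ cycloadduct (C5′=C6′; 7′α-OTBS; 8′α-CHO; 9′β-but-3-enyl; 10′β-CH3; 3′-ethylene ketal)
Conditions: (S)-1-(2-methylphenyl)-3,3-diphenyltetrahydro-1H,3H-pyrrolo[1,2-c][1,3,2]oxazaborole (20 mol%), Tf2NH (18 mol%), CH2Cl2, −78 → −40 °C; Et3N quench
Reagents that add atoms: none
Why: This is a normal-electron-demand Diels–Alder reaction in which the boron Lewis acid lowers the LUMO of enal 13 while the silyloxy group raises the HOMO of diene 10 and puts its largest coefficient on C10′, so C10′ bonds to the β-carbon C9′ and C7′ to the α-carbon C8′ in a concerted, asynchronous [4+2] event. The closest known reaction type is the oxazaborolidinium-catalysed Diels–Alder reaction of enals with silyloxy dienes, together with cycloadditions of 2-methyl-1-vinylcyclohexenes that create an angular methyl. Ring B′ is closed onto ring A′ by intermolecular [4+2] cycloaddition, both bonds forming in one step. C10′ is set by the diene face selected by the catalyst (the diene is achiral), C8′ and C9′ by the E geometry of 13 with the formyl group endo (CHO α, chain β and cis to the C10′ methyl), and C7′ by the E geometry of the dienol ether in the same endo arrangement (OTBS cis to CHO). The step needs ortho regioselectivity, endo selectivity and facial selectivity, secured in turn by the C7′ oxygen donor, the Lewis-acid-bound formyl group and the catalyst. The terminal alkene of 13 is unactivated and should stay untouched.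

**Step 7**
Reactants: 14 cycloadduct aldehyde
Product: 16 8′α-methyl compound (14 with CHO replaced by CH3), via tosylhydrazone 15 (not isolated)
Conditions: TsNHNH2, EtOH, rt; concentrate; catecholborane, CHCl3, 0 °C; NaOAc·3H2O, 60 °C
Reagents that add atoms: none
Why: Tosylhydrazone formation and hydride reduction with catecholborane give an alkyldiazene that loses N2 (a mild Wolff–Kishner-type deoxygenation), turning CHO into the C8′ methyl without strong base, so the β-silyloxy aldehyde cannot eliminate and C8′ keeps its configuration.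

**Step 8**
Reactants: 16 terminal alkene; 17 (E)-but-2-enal
Product: 18 (E)-enal (16 with the side chain on C9′ now CH2CH2CH=CH–CHO)
Conditions: second-generation Hoveyda–Grubbs catalyst [RuCl2(H2IMes)(=CH-C6H4-2-O-i-Pr)] (5 mol%), (E)-but-2-enal (5 equiv), CH2Cl2, 40 °C
Reagents that add atoms: (E)-but-2-enal, C/C=C/C=O
Why: Olefin cross-metathesis of the terminal alkene with excess crotonaldehyde should give the (E)-enal, the C5′=C6′ alkene being inert because it lies between two quaternary carbons.

**Step 9**
Reactants: 18 enal; 10 silyloxy diene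
Product: 19 bis-adduct aldehyde (new ring B: C5=C6; 7α-OTBS; 8α-CHO; 9β-C11; 10β-CH3; 3-ethylene ketal)
Conditions: as step 6 with 30 mol% catalyst, CH2Cl2, −78 → −40 °C
Reagents that add atoms: none
Why: A second catalyst-controlled endo Diels–Alder reaction of the same type as step 6 builds ring B with C9, C10 and C7 set by the same elements, the stereocentres of 18 being too remote to interfere, so the same catalyst antipode should give the homochiral half.

**Step 10**
Reactants: 19 bis-adduct aldehyde; 20 trimethoxymethane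
Product: 21 dimethyl acetal of 19
Conditions: HC(OMe)3, PPTS (cat.), MeOH, rt
Reagents that add atoms: trimethoxymethane, COC(OC)OC
Why: Acetalisation masks the β-silyloxy aldehyde so that the fluoride, acylation and palladium steps cannot cause β-elimination or retro-aldol cleavage.

**Step 11**
Reactants: 21 bis-silyl ether
Product: 22 7α,7′α-diol
Conditions: TBAF (3 equiv), THF, 0 °C → 40 °C
Reagents that add atoms: none
Why: Fluoride cleaves both secondary silyl ethers with retention, acetal and ketals being inert.

**Step 12**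
Reactants: 22 diol; 23 acetic formic anhydride
Product: 24 7α,7′α-bis(formate)
Conditions: preformed acetic formic anhydride, pyridine, CH2Cl2, 0 °C → rt
Reagents that add atoms: acetic formic anhydride, O=COC(C)=O
Why: O-Formylation with the mixed anhydride transfers the small formyl group to both hindered allylic alcohols with retention, installing the internal hydride source.

**Step 13**
Reactants: 24 bis(formate)
Product: 25 bis-cis-fused diene (5β-H and 5′β-H; C6=C7 and C6′=C7′)
Conditions: Pd(OAc)2 (10 mol%), n-Bu3P (40 mol%), 1,4-dioxane, 100 °C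
Reagents that add atoms: none
Why: Palladium-catalysed hydrogenolysis of allylic formates (Tsuji–Trost-type ionisation anti to the 7α-formate, decarboxylation to a palladium hydride, hydride transfer from the metal to the more substituted allyl terminus) should place H on the β face of C5 and C5′, cis to the C10 methyls, and move the alkenes to C6=C7 and C6′=C7′.

**Step 14**
Reactants: 25 acetal bis-ketal
Product: 27 conjugated enal-dione (C7=C8–CHO; 3,3′-dione; C6′=C7′), via β,γ-unsaturated aldehyde 26 (not isolated)
Conditions: p-TsOH·H2O, acetone/H2O, 50 °C; then DBU, CH2Cl2, rt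
Reagents that add atoms: water, O
Why: Aqueous acid hydrolyses the dimethyl acetal and both dioxolanes, and DBU then moves the β,γ-alkene of the free aldehyde into conjugation by γ-protonation of its dienolate, which fixes C7=C8 while the unactivated C6′=C7′ alkene stays.

**Step 15**
Reactants: 27 enal-dione
Product: 28 triol (C26-OH; 3α-OH; 3′α-OH)
Conditions: NaBH4, CeCl3·7H2O, MeOH, −40 → 0 °C
Reagents that add atoms: none
Why: Luche reduction reduces the enal 1,2 and both ketones by hydride attack on the convex β face of each cis-fused ring A, away from ring B, which should give the equatorial 3α and 3′α alcohols as in reductions of 5β-3-keto steroids.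

**Step 16**
Reactants: 28 triol
Product: 29 6′,7′-dihydro triol
Conditions: 2-nitrobenzenesulfonylhydrazide, Et3N, CH2Cl2, rt
Reagents that add atoms: none
Why: Diimide generated in the flask reduces the unhindered cis-disubstituted C6′=C7′ alkene much faster than the trisubstituted C7=C8 alkene; no stereocentre is formed.

**Step 17**
Reactants: 29 triol; 30 N-chlorosuccinimide
Product: 31 allylic chloride (C26-Cl)
Conditions: NCS, Me2S, CH2Cl2, −20 → 0 °C
Reagents that add atoms: N-chlorosuccinimide, O=C1CCC(=O)N1Cl
Why: Corey–Kim chlorination converts only the primary allylic alcohol, because only its alkoxysulfonium ion is displaced by chloride at low temperature while the hindered secondary ones revert on work-up.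

**Step 18**
Reactants: 31 allylic chloride
Product: 32 target diol
Conditions: LiEt3BH (excess), THF, 0 °C → rt; aqueous work-up
Reagents that add atoms: none
Why: SN2 hydride displacement of the primary allylic chloride gives the C8 methyl with the alkene kept at C7=C8, and the lithium alkoxides of the two hydroxyls are protonated on work-up.

**Compound list**
1 | 2,2-dimethylcyclohexane-1,3-dione | CC1(C)C(=O)CCCC1=O | starting material
2 | ethane-1,2-diol | OCCO | starting material
3 | 6,6-dimethyl-1,4-dioxaspiro[4.5]decan-7-one | CC1(C)C(=O)CCCC12OCCO2 | intermediate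
4 | iodomethane | CI | starting material
5 | 6,6,8-trimethyl-1,4-dioxaspiro[4.5]decan-7-one (racemic) | CC1CCC2(OCCO2)C(C)(C)C1=O | intermediate
6 | (Z)-1-bromo-2-ethoxyethene | CCO/C=C\Br | starting material
7 | 7-[(Z)-2-ethoxyethenyl]-6,6,8-trimethyl-1,4-dioxaspiro[4.5]decan-7-ol (diastereomer mixture, not isolated) | CCO/C=C\C1(O)C(C)CCC2(OCCO2)C1(C)C | intermediate
8 | 2-(6,6,8-trimethyl-1,4-dioxaspiro[4.5]decan-7-ylidene)acetaldehyde (racemic, alkene isomers) | CC1CCC2(OCCO2)C(C)(C)C1=CC=O | intermediate
9 | tert-butyldimethylsilyl trifluoromethanesulfonate | CC(C)(C)[Si](C)(C)OS(=O)(=O)C(F)(F)F | starting material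
10 | tert-butyl(dimethyl){[(E)-2-(6,6,8-trimethyl-1,4-dioxaspiro[4.5]dec-7-en-7-yl)ethenyl]oxy}silane (achiral diene) | CC1=C(/C=C/O[Si](C)(C)C(C)(C)C)C(C)(C)C2(CC1)OCCO2 | intermediate
11 | pent-4-enal | C=CCCC=O | starting material
12 | 2-(triphenyl-λ5-phosphanylidene)acetaldehyde | O=CC=P(c1ccccc1)(c1ccccc1)c1ccccc1 | starting material
13 | (2E)-hepta-2,6-dienal | C=CCC/C=C/C=O | intermediate
14 | ring A′B′ unit: 3′,3′-ethylenedioxy-4′,4′,10′β-trimethyl-Δ5′(6′)-octalin with 7′α-OTBS, 8′α-CHO, 9′β-(but-3-enyl) | C=CCC[C@H]1[C@H](C=O)[C@H](O[Si](C)(C)C(C)(C)C)C=C2C(C)(C)C3(OCCO3)CC[C@@]21C | intermediate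
15 | (E)-tosylhydrazone of 14 (not isolated) | C=CCC[C@H]1[C@H](/C=N/NS(=O)(=O)c2ccc(C)cc2)[C@H](O[Si](C)(C)C(C)(C)C)C=C2C(C)(C)C3(OCCO3)CC[C@@]21C | intermediate
16 | 14 with 8′α-CH3 in place of CHO | C=CCC[C@H]1[C@H](C)[C@H](O[Si](C)(C)C(C)(C)C)C=C2C(C)(C)C3(OCCO3)CC[C@@]21C | intermediate
17 | (E)-but-2-enal | C/C=C/C=O | starting material
18 | 16 with 9′β-[(E)-5-oxopent-3-enyl] side chain | O=C/C=C/CC[C@H]1[C@H](C)[C@H](O[Si](C)(C)C(C)(C)C)C=C2C(C)(C)C3(OCCO3)CC[C@@]21C | intermediate
19 | bis-adduct: second unit (3,3-ethylenedioxy-4,4,10β-trimethyl-Δ5(6)-octalin, 7α-OTBS, 8α-CHO) joined from C9 (β) through C11H2–C12H2 to C9′ of the unit of 16 | O=C[C@@H]1[C@H](O[Si](C)(C)C(C)(C)C)C=C2C(C)(C)C3(OCCO3)CC[C@]2(C)[C@H]1CC[C@H]1[C@H](C)[C@H](O[Si](C)(C)C(C)(C)C)C=C2C(C)(C)C3(OCCO3)CC[C@@]21C | intermediate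
20 | trimethoxymethane | COC(OC)OC | starting material
21 | 19 with 8α-CH(OMe)2 | COC(OC)[C@@H]1[C@H](O[Si](C)(C)C(C)(C)C)C=C2C(C)(C)C3(OCCO3)CC[C@]2(C)[C@H]1CC[C@H]1[C@H](C)[C@H](O[Si](C)(C)C(C)(C)C)C=C2C(C)(C)C3(OCCO3)CC[C@@]21C | intermediate
22 | 7α,7′α-diol from 21 | COC(OC)[C@@H]1[C@H](O)C=C2C(C)(C)C3(OCCO3)CC[C@]2(C)[C@H]1CC[C@H]1[C@H](C)[C@H](O)C=C2C(C)(C)C3(OCCO3)CC[C@@]21C | intermediate
23 | acetic formic anhydride | O=COC(C)=O | starting material
24 | 7α,7′α-bis(formate) of 22 | COC(OC)[C@@H]1[C@H](OC=O)C=C2C(C)(C)C3(OCCO3)CC[C@]2(C)[C@H]1CC[C@H]1[C@H](C)[C@H](OC=O)C=C2C(C)(C)C3(OCCO3)CC[C@@]21C | intermediate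
25 | bis-cis-fused diene: 5β-H, 5′β-H, C6=C7, C6′=C7′, 8α-CH(OMe)2, 8′α-CH3, 3- and 3′-ethylene ketals | COC(OC)[C@@H]1C=C[C@@H]2C(C)(C)C3(OCCO3)CC[C@]2(C)[C@H]1CC[C@H]1[C@H](C)C=C[C@@H]2C(C)(C)C3(OCCO3)CC[C@@]21C | intermediate
26 | β,γ-unsaturated aldehyde 3,3′-dione (8α-CHO, C6=C7; not isolated) | O=C[C@@H]1C=C[C@@H]2C(C)(C)C(=O)CC[C@]2(C)[C@H]1CC[C@H]1[C@H](C)C=C[C@@H]2C(C)(C)C(=O)CC[C@@]21C | intermediate
27 | conjugated enal 3,3′-dione (C7=C8–CHO; C6′=C7′) | O=CC1=CC[C@@H]2C(C)(C)C(=O)CC[C@]2(C)[C@H]1CC[C@H]1[C@H](C)C=C[C@@H]2C(C)(C)C(=O)CC[C@@]21C | intermediate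
28 | triol: C26-OH, 3α-OH, 3′α-OH, C7=C8, C6′=C7′ | OCC1=CC[C@@H]2C(C)(C)[C@H](O)CC[C@]2(C)[C@H]1CC[C@H]1[C@H](C)C=C[C@@H]2C(C)(C)[C@H](O)CC[C@@]21C | intermediate
29 | 6′,7′-dihydro triol | OCC1=CC[C@@H]2C(C)(C)[C@H](O)CC[C@]2(C)[C@H]1CC[C@H]1[C@H](C)CC[C@@H]2C(C)(C)[C@H](O)CC[C@@]21C | intermediate
30 | N-chlorosuccinimide | O=C1CCC(=O)N1Cl | starting material
31 | C26 allylic chloride of 29 | ClCC1=CC[C@@H]2C(C)(C)[C@H](O)CC[C@]2(C)[C@H]1CC[C@H]1[C@H](C)CC[C@@H]2C(C)(C)[C@H](O)CC[C@@]21C | intermediate
32 | target: cis,cis-fused onocer-7-ene-3α,3′α-diol with 8′α-CH3 | CC1=CC[C@@H]2C(C)(C)[C@H](O)CC[C@]2(C)[C@H]1CC[C@H]1[C@H](C)CC[C@@H]2C(C)(C)[C@H](O)CC[C@@]21C | target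

**Totals**
Total step count: 18. Longest linear sequence: 17 (steps 1–4 and 6–18).

**Steps most likely to fail**

1. Step 6 (the same risk holds for step 9). The cycloaddition may be slow at the fully substituted diene terminus C10′. Acid-promoted loss of the silyl dienol ether, or Michael addition without ring closure, could then overtake it, and facial discrimination by the catalyst may be poor. The fallback replaces catalyst control by auxiliary control; it sets out from 10 and 11 and returns at 14. Pent-4-enal 11 is condensed under Horner–Wadsworth–Emmons conditions (LiCl, i-Pr2NEt, MeCN) with (R)-4-benzyl-3-[(diethoxyphosphoryl)acetyl]-1,3-oxazolidin-2-one to give (R)-4-benzyl-3-[(2E)-hepta-2,6-dienoyl]-1,3-oxazolidin-2-one F1. Cycloaddition of F1 with diene 10 under Me2AlCl (CH2Cl2, −78 → −30 °C) should give the imide cycloadduct F2. The chelated s-cis imide exposes the face remote from the benzyl group, and the acyl group adds endo. LiBH4 (THF, 1 equiv H2O) should then release the primary alcohol F3, and Dess–Martin oxidation returns to aldehyde 14.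

2. Step 13. Hydride transfer may go to the less hindered allyl terminus C7/C7′, with no transposition and no new C5 stereocentre. β-Hydride elimination to a ring-B diene is also possible, because C5 lies between two quaternary carbons. The fallback is a sigmatropic reductive transposition; it sets out from diol 22 and returns at 25. Mitsunobu reaction of 22 with 2-nitrobenzenesulfonylhydrazide (PPh3, diethyl azodicarboxylate, THF, −30 °C) should give, with inversion, the 7β,7′β-bis(N-sulfonylhydrazine) F4. On warming to rt F4 loses the sulfinic acid to give the allylic diazenes, which undergo suprafacial retro-ene loss of N2. This delivers H to the β face of C5 and C5′ and shifts the alkenes to C6=C7 and C6′=C7′, giving 25.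

3. Step 3. Proton transfer from the hindered ketone to the vinyllithium (enolisation) may outrun carbonyl addition. The fallback joins the two carbons by cross-coupling; it sets out from 5 and returns at 10. Ketone 5 is converted with KN(SiMe3)2 and PhNTf2 into 6,6,8-trimethyl-1,4-dioxaspiro[4.5]dec-7-en-7-yl trifluoromethanesulfonate F5. Suzuki–Miyaura coupling with (E)-2-ethoxyvinylboronic acid pinacol ester (Pd(PPh3)4, K3PO4, dioxane/H2O, 80 °C) should give 7-[(E)-2-ethoxyethenyl]-6,6,8-trimethyl-1,4-dioxaspiro[4.5]dec-7-ene F6. Brief dilute acid should give 2-(6,6,8-trimethyl-1,4-dioxaspiro[4.5]dec-7-en-7-yl)acetaldehyde F7. Silylation as in step 4 (TBSOTf, Et3N) then leads to diene 10; the E isomer should be favoured because it avoids the clash between the silyloxy group and the ring substituents.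

**Further compounds**
F1 | step 6 | (R)-4-benzyl-3-[(2E)-hepta-2,6-dienoyl]-1,3-oxazolidin-2-one | C=CCC/C=C/C(=O)N1[C@H](Cc2ccccc2)COC1=O
F2 | step 6 | imide cycloadduct (14 with 8′α-C(=O)-oxazolidinone in place of CHO) | C=CCC[C@H]1[C@H](C(=O)N2[C@H](Cc3ccccc3)COC2=O)[C@H](O[Si](C)(C)C(C)(C)C)C=C2C(C)(C)C3(OCCO3)CC[C@@]21C
F3 | step 6 | primary alcohol (14 with 8′α-CH2OH in place of CHO) | C=CCC[C@H]1[C@H](CO)[C@H](O[Si](C)(C)C(C)(C)C)C=C2C(C)(C)C3(OCCO3)CC[C@@]21C
F4 | step 13 | 7β,7′β-bis[N-(2-nitrobenzenesulfonyl)hydrazin-1-yl] compound from 22 | COC(OC)[C@@H]1[C@@H](N(N)S(=O)(=O)c2ccccc2[N+](=O)[O-])C=C2C(C)(C)C3(OCCO3)CC[C@]2(C)[C@H]1CC[C@H]1[C@H](C)[C@@H](N(N)S(=O)(=O)c2ccccc2[N+](=O)[O-])C=C2C(C)(C)C3(OCCO3)CC[C@@]21C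
F5 | step 3 | 6,6,8-trimethyl-1,4-dioxaspiro[4.5]dec-7-en-7-yl trifluoromethanesulfonate | CC1=C(OS(=O)(=O)C(F)(F)F)C(C)(C)C2(CC1)OCCO2
F6 | step 3 | 7-[(E)-2-ethoxyethenyl]-6,6,8-trimethyl-1,4-dioxaspiro[4.5]dec-7-ene | CCO/C=C/C1=C(C)CCC2(OCCO2)C1(C)C
F7 | step 3 | 2-(6,6,8-trimethyl-1,4-dioxaspiro[4.5]dec-7-en-7-yl)acetaldehyde | O=CCC1=C(C)CCC2(OCCO2)C1(C)C
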